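**Retrosynthetic overview**
- The strategy rests on ring A, the 2,4-disubstituted furan (O1', C2', C3', C4', C5') whose C2' carries the CH2 bridge to C3 of ring B. The carbon string C5'–C4'–C3'–C2'–CH2 is the backbone of a (Z)-pent-2-en-4-yn-1-ol, so forming the O1'–C2' bond delivers ring A and the bridge together.
- Disconnection 1: the C5–C6 bond and the Z C6=C7 alkene of the decenoate come from a 3-(ring A)propylcopper reagent, propyne and an iodo ester made from the (R)-half-ester, which supplies the C3 stereocentre.
- Disconnection 2 (key): ring A opens to the (Z)-enynol; in the forward direction a 5-exo-dig O1'–C2' closure is followed by aromatising proton shift.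
- Disconnection 3: the enynol comes from Sonogashira coupling of a (Z)-3-iodo allylic alcohol (anti-carbomagnesiation and iodination of propargyl alcohol) with 3-ethynylfuran (from 3-furaldehyde).
- Ring order: ring B is bought; ring A is the only ring formed (step 4).

Key step: step 4

Assumption: (3-bromopropoxy)(tert-butyl)dimethylsilane, dimethyl (1-diazo-2-oxopropyl)phosphonate and the (R)-half-ester are taken as purchasable, the last in enantiopure form; no step acts at its stereocentre.

**Step 1**
Reactants: 1 prop-2-yn-1-ol (propargyl alcohol); 2 (3-bromopropoxy)(tert-butyl)dimethylsilane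
Product: 5 (2Z)-2-{3-[(tert-butyldimethylsilyl)oxy]propyl}-3-iodoprop-2-en-1-ol, via Grignard reagent 3 (not isolated), via oxamagnesacycle 4 (not isolated)
Conditions: 2 (2.6 equiv), Mg, Et2O, reflux; then 1, CuI (10 mol %), Et2O, −10 °C → rt; then I2, Et2O–THF, −30 → 0 °C
Reagents that add atoms: iodine, [I][I]
Why: CuI-catalysed anti-carbomagnesiation of the propargylic magnesium alkoxide (Duboudin reaction) puts the alkyl group on C2 and magnesium on C3 inside a five-membered chelate, so iodinolysis with retention should place iodine cis to the hydroxymethyl group (Z alkene).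

**Step 2**
Reactants: 6 furan-3-carbaldehyde (3-furaldehyde)
Product: 7 3-ethynylfuran
Conditions: dimethyl (1-diazo-2-oxopropyl)phosphonate, K2CO3, MeOH, 0 °C → rt; extracted into pentane and used as a solution (volatile)
Reagents that add atoms: dimethyl (1-diazo-2-oxopropyl)phosphonate, CC(=O)C(=[N+]=[N-])P(=O)(OC)OC
Why: Ohira–Bestmann (Seyferth–Gilbert) homologation: the diazophosphonate anion released by methanolysis adds to the aldehyde, and loss of dimethyl phosphate and N2 with a 1,2-hydrogen shift of the alkylidene carbene should give the terminal alkyne under conditions a furan tolerates.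

**Step 3**
Reactants: 5 (2Z)-2-{3-[(tert-butyldimethylsilyl)oxy]propyl}-3-iodoprop-2-en-1-ol; 7 3-ethynylfuran
Product: 8 (2Z)-2-{3-[(tert-butyldimethylsilyl)oxy]propyl}-5-(furan-3-yl)pent-2-en-4-yn-1-ol
Conditions: PdCl2(PPh3)2 (3 mol %), CuI (6 mol %), Et3N, THF (degassed), rt
Reagents that add atoms: none
Why: Sonogashira coupling: oxidative addition of zerovalent palladium into the vinyl C–I bond and transmetalation from the copper acetylide both proceed with retention, so the alkynyl group should end cis to the free hydroxymethyl group.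

**Step 4**
Reactants: 8 (2Z)-2-{3-[(tert-butyldimethylsilyl)oxy]propyl}-5-(furan-3-yl)pent-2-en-4-yn-1-ol
Product: 10 tert-butyl{3-[5-(furan-3-ylmethyl)furan-3-yl]propoxy}dimethylsilane, via alkylidene dihydrofuran 9 (not isolated)
Conditions: KOtBu (0.5 equiv), 18-crown-6 (0.5 equiv), THF–tBuOH, rt
Reagents that add atoms: none
Why: tert-Butoxide deprotonates the C5' hydroxyl, and the potassium alkoxide, held next to the alkyne by the Z alkene, adds anti to the proximal alkyne carbon so that the O1'–C2' bond forms and ring A closes in 5-exo-dig mode; the vinyl anion developing on the distal carbon is stabilised by ring B and is protonated by tBuOH to give the (Z)-alkylidene dihydrofuran 9. Deprotonation of 9 at C5' and reprotonation at the exocyclic carbon, a base-mediated prototropic shift driven by the aromaticity of ring A, should then turn that carbon into the CH2 bridge between rings A and B. The closest known reaction type is the base-catalysed cycloisomerisation of (Z)-2-en-4-yn-1-ols (β-alkynyl allylic alcohols) to 2,4-disubstituted furans. No stereocentre is formed. The step needs 5-exo attack at C2' rather than 6-endo attack at the furyl-bearing carbon; this is secured by the cis hydroxymethyl group fixed in step 1, by the exo trajectory favoured for five-membered closure onto an alkyne, and by the anionic polarity, which places the developing carbanion next to ring B only in the exo mode. The primary silyl ether and ring B should be inert to KOtBu at room temperature.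

**Step 5**
Reactants: 10 tert-butyl{3-[5-(furan-3-ylmethyl)furan-3-yl]propoxy}dimethylsilane
Product: 11 3-[5-(furan-3-ylmethyl)furan-3-yl]propan-1-ol
Conditions: Bu4NF, THF, 0 °C → rt
Reagents that add atoms: none
Why: Fluoride-mediated desilylation cleaves the Si–O bond (strong Si–F bond) under conditions to which both furans and the bis-furyl methane are inert.

**Step 6**
Reactants: 11 3-[5-(furan-3-ylmethyl)furan-3-yl]propan-1-ol
Product: 12 4-(3-bromopropyl)-2-(furan-3-ylmethyl)furan
Conditions: CBr4, PPh3, CH2Cl2, 0 °C
Reagents that add atoms: carbon tetrabromide, BrC(Br)(Br)Br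
Why: Appel reaction: the alkoxyphosphonium ion is displaced by bromide in an SN2 step under near-neutral conditions that should spare the acid-sensitive furans.

**Step 7**
Reactants: 13 (3R)-5-methoxy-3-methyl-5-oxopentanoic acid (methyl hydrogen (R)-3-methylglutarate)
Product: 14 methyl (3R)-5-hydroxy-3-methylpentanoate
Conditions: BH3·SMe2, THF, −10 °C → rt; MeOH quench; used at once
Reagents that add atoms: none
Why: Borane reduces the free carboxylic acid through its acyloxyborane much faster than the methyl ester and does not touch C3; the hydroxy ester is carried on directly to avoid lactonisation.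

**Step 8**
Reactants: 14 methyl (3R)-5-hydroxy-3-methylpentanoate
Product: 15 methyl (3S)-5-iodo-3-methylpentanoate
Conditions: I2, PPh3, imidazole, CH2Cl2, 0 °C → rt
Reagents that add atoms: iodine, [I][I]
Why: Garegg–Samuelsson (Appel-type) iodination of the primary alcohol by SN2 displacement; C3 is unchanged, and its descriptor becomes S only because the CH2CH2I branch now outranks CH2CO2Me.

**Step 9**
Reactants: 12 4-(3-bromopropyl)-2-(furan-3-ylmethyl)furan; 16 propyne; 15 methyl (3S)-5-iodo-3-methylpentanoate
Product: 20 methyl (3R,6Z)-10-[5-(furan-3-ylmethyl)furan-3-yl]-3,7-dimethyldec-6-enoate, via Grignard reagent 17 (not isolated), via alkylcopper 18 (not isolated), via alkenylcopper 19 (not isolated)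
Conditions: 12, Mg, Et2O, reflux; CuBr·SMe2 (1.05 equiv), Et2O–Me2S, −45 °C; 16 (excess), −25 °C; then 15, P(OEt)3, HMPA, −30 °C → rt
Reagents that add atoms: none
Why: Normant carbocupration followed by alkylation: the alkylcopper–MgBr2 reagent adds syn across propyne with carbon to the internal and copper to the terminal alkyne carbon, and the alkenylcopper is alkylated by the primary iodide with retention, so the furylpropyl and ester chains should end cis (6Z), while the ester and C3 of 15 are untouched (descriptor R again through the priority change).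

**Compound list**
1 | prop-2-yn-1-ol (propargyl alcohol) | OCC#C | starting material
2 | (3-bromopropoxy)(tert-butyl)dimethylsilane | CC(C)(C)[Si](C)(C)OCCCBr | starting material
3 | {3-[(tert-butyldimethylsilyl)oxy]propyl}magnesium bromide | CC(C)(C)[Si](C)(C)OCCC[Mg]Br | intermediate (not isolated)
4 | 4-{3-[(tert-butyldimethylsilyl)oxy]propyl}-2,5-dihydro-1,2-oxamagnesole (five-membered chelate O–Mg–CH=C(R)–CH2, magnesium cis to the CH2O group) | CC(C)(C)[Si](C)(C)OCCCC1=C[Mg]OC1 | intermediate (not isolated)
5 | (2Z)-2-{3-[(tert-butyldimethylsilyl)oxy]propyl}-3-iodoprop-2-en-1-ol | OC/C(CCCO[Si](C)(C)C(C)(C)C)=C\I | intermediate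
6 | furan-3-carbaldehyde | O=Cc1ccoc1 | starting material
7 | 3-ethynylfuran | C#Cc1ccoc1 | intermediate
8 | (2Z)-2-{3-[(tert-butyldimethylsilyl)oxy]propyl}-5-(furan-3-yl)pent-2-en-4-yn-1-ol | OC/C(CCCO[Si](C)(C)C(C)(C)C)=C\C#Cc1ccoc1 | intermediate
9 | tert-butyl({3-[(5Z)-5-(furan-3-ylmethylidene)-2,5-dihydrofuran-3-yl]propoxy})dimethylsilane | CC(C)(C)[Si](C)(C)OCCCC1=C/C(=C/c2ccoc2)OC1 | intermediate (not isolated)
10 | tert-butyl{3-[5-(furan-3-ylmethyl)furan-3-yl]propoxy}dimethylsilane | CC(C)(C)[Si](C)(C)OCCCc1coc(Cc2ccoc2)c1 | intermediate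
11 | 3-[5-(furan-3-ylmethyl)furan-3-yl]propan-1-ol | OCCCc1coc(Cc2ccoc2)c1 | intermediate
12 | 4-(3-bromopropyl)-2-(furan-3-ylmethyl)furan | BrCCCc1coc(Cc2ccoc2)c1 | intermediate
13 | (3R)-5-methoxy-3-methyl-5-oxopentanoic acid | COC(=O)C[C@H](C)CC(=O)O | starting material
14 | methyl (3R)-5-hydroxy-3-methylpentanoate | COC(=O)C[C@H](C)CCO | intermediate
15 | methyl (3S)-5-iodo-3-methylpentanoate | COC(=O)C[C@H](C)CCI | intermediate
16 | propyne | CC#C | starting material
17 | {3-[5-(furan-3-ylmethyl)furan-3-yl]propyl}magnesium bromide | Br[Mg]CCCc1coc(Cc2ccoc2)c1 | intermediate (not isolated)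
18 | {3-[5-(furan-3-ylmethyl)furan-3-yl]propyl}copper (as its MgBr2·SMe2 complex) | [Cu]CCCc1coc(Cc2ccoc2)c1 | intermediate (not isolated)
19 | {(1Z)-5-[5-(furan-3-ylmethyl)furan-3-yl]-2-methylpent-1-en-1-yl}copper | [Cu]/C=C(/C)CCCc1coc(Cc2ccoc2)c1 | intermediate (not isolated)
20 | methyl (3R,6Z)-10-[5-(furan-3-ylmethyl)furan-3-yl]-3,7-dimethyldec-6-enoate | COC(=O)C[C@H](C)CC/C=C(/C)CCCc1coc(Cc2ccoc2)c1 | target

**Totals**
Total step count: 9. Longest linear sequence: 6 steps (steps 1, 3, 4, 5, 6, 9; equally 2, 3, 4, 5, 6, 9).

**Steps most likely to fail**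

Step 9. The alkylation of the alkenylcopper by the unactivated primary iodide may be slow, so that on warming the organocopper decomposes, dimerises or is simply protonated on work-up, and some alkylcopper may be alkylated before it has added to propyne. Fallback: setting out from 12, the sequence is run as in step 9 up to alkenylcopper 19, which is then quenched with I2 (−50 → 0 °C) and should give, with retention, 2-(furan-3-ylmethyl)-4-[(4Z)-5-iodo-4-methylpent-4-en-1-yl]furan F1. Separately, 15 is treated with Zn dust and LiCl in THF to give iodo[(3S)-5-methoxy-3-methyl-5-oxopentyl]zinc F2. Negishi coupling of F1 with F2 (Pd(PPh3)4, THF, 40 °C) should proceed with retention of alkene geometry and comes back to the route at 20.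

Step 4. The alkoxide may close in the 6-endo sense, the proton shift to the aromatic ring may stall at the alkylidene dihydrofuran, or the enyne may oligomerise under base. Fallback: ring A is made instead by oxidative cyclodehydration of a (Z)-ene-1,4-diol, setting out from 6 and 5. Wittig reaction of 6 with (methoxymethyl)triphenylphosphonium chloride and KOtBu in THF should give 3-(2-methoxyethenyl)furan F3 (E/Z mixture), and brief hydrolysis with dilute HCl in THF–water at 0 °C should give 2-(furan-3-yl)acetaldehyde F4, used crude. Nozaki–Hiyama–Kishi addition of 5 to F4 (CrCl2, NiCl2 catalyst, DMF, rt) should give (2Z)-2-{3-[(tert-butyldimethylsilyl)oxy]propyl}-5-(furan-3-yl)pent-2-ene-1,4-diol F5 with the alkene geometry retained. MnO2 in CH2Cl2 should oxidise the primary allylic alcohol to (2Z)-2-{3-[(tert-butyldimethylsilyl)oxy]propyl}-5-(furan-3-yl)-4-hydroxypent-2-enal F6, which closes to the lactol 3-{3-[(tert-butyldimethylsilyl)oxy]propyl}-5-(furan-3-ylmethyl)-2,5-dihydrofuran-2-ol F7. A catalytic amount of pyridinium p-toluenesulfonate then removes water and comes back to the route at 10.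

Step 1. The γ-silyloxy Grignard reagent may be lost by protonation or 1,3-elimination before it adds, carbomagnesiation may stay incomplete, and iodination of the excess reagent may complicate isolation. Fallback: the Z trisubstituted alkene is set by olefination instead, setting out from 7 and 2 and bypassing 5 and step 3. Formylation of 7 (nBuLi, THF, −78 °C; DMF; quench into aqueous KH2PO4) should give 3-(furan-3-yl)prop-2-ynal F8. Alkylation of methyl bis(2,2,2-trifluoroethoxy)phosphorylacetate with 2 (NaH, DMF, NaI catalyst) should give methyl 2-[bis(2,2,2-trifluoroethoxy)phosphoryl]-5-[(tert-butyldimethylsilyl)oxy]pentanoate F9. Still–Gennari olefination of F8 with F9 (KN(SiMe3)2, 18-crown-6, THF, −78 °C) should give methyl (2Z)-2-{3-[(tert-butyldimethylsilyl)oxy]propyl}-5-(furan-3-yl)pent-2-en-4-ynoate F10 with the ester cis to the alkynyl group. Reduction with iBu2AlH (CH2Cl2, −78 °C) comes back to the route at 8.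

**Further compounds**
F1 | step 9 | 2-(furan-3-ylmethyl)-4-[(4Z)-5-iodo-4-methylpent-4-en-1-yl]furan | I/C=C(/C)CCCc1coc(Cc2ccoc2)c1
F2 | step 9 | iodo[(3S)-5-methoxy-3-methyl-5-oxopentyl]zinc | COC(=O)C[C@H](C)CC[Zn]I
F3 | step 4 | 3-(2-methoxyethenyl)furan (E/Z mixture) | COC=Cc1ccoc1
F4 | step 4 | 2-(furan-3-yl)acetaldehyde | O=CCc1ccoc1
F5 | step 4 | (2Z)-2-{3-[(tert-butyldimethylsilyl)oxy]propyl}-5-(furan-3-yl)pent-2-ene-1,4-diol (C4 racemic) | OC/C(CCCO[Si](C)(C)C(C)(C)C)=C\C(O)Cc1ccoc1
F6 | step 4 | (2Z)-2-{3-[(tert-butyldimethylsilyl)oxy]propyl}-5-(furan-3-yl)-4-hydroxypent-2-enal | O=C/C(CCCO[Si](C)(C)C(C)(C)C)=C\C(O)Cc1ccoc1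
F7 | step 4 | 3-{3-[(tert-butyldimethylsilyl)oxy]propyl}-5-(furan-3-ylmethyl)-2,5-dihydrofuran-2-ol | OC1OC(Cc2ccoc2)C=C1CCCO[Si](C)(C)C(C)(C)C
F8 | step 1 | 3-(furan-3-yl)prop-2-ynal | O=CC#Cc1ccoc1
F9 | step 1 | methyl 2-[bis(2,2,2-trifluoroethoxy)phosphoryl]-5-[(tert-butyldimethylsilyl)oxy]pentanoate | COC(=O)C(CCCO[Si](C)(C)C(C)(C)C)P(=O)(OCC(F)(F)F)OCC(F)(F)F
F10 | step 1 | methyl (2Z)-2-{3-[(tert-butyldimethylsilyl)oxy]propyl}-5-(furan-3-yl)pent-2-en-4-ynoate | COC(=O)/C(CCCO[Si](C)(C)C(C)(C)C)=C\C#Cc1ccoc1
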